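**Plan**

- Labels: the cyclohexene carbons are C-a (on C3 of quinolone A), C-b (=CH), C-c (CH3, O-B), C-d (CH2), C-e (H, C3' of quinolone B) and C-f (H, CMe2); O-A joins CMe2 to C4 of A (ring A) and O-B joins C-c to C4' of B (ring B).
- Retrosynthesis: cut O-B–C-c while moving the alkene from C-a=C-b back to C-b=C-c; then cut O-A–CMe2 and the two C–CH3 bonds (C-f carbinol back to a C-f aldehyde); then cut C-d–C-e and C-f–C-a of the carbocycle; finally cut the C3–C and C3'–C bonds to two 3-iodoquinolones made from one monomer.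
- Enabling feature: C-e and C-f are vicinal trans CH centres lying between aryl-bearing C-a and methyl-bearing C-c, which is the adduct pattern of a 1-aryl-3-methylbuta-1,3-diene (C-a to C-d) and an E β-aryl enal (C-e, C-f).
- Forward order: quinolone monomer, two O4-protected 3-iodides, diene and enal by Suzuki–Miyaura couplings, carbocycle by Diels–Alder reaction, then the dimethylpyran ring A, and the bridged ether ring B last.
- Stereochemistry: the (5R)-imidazolidinone salt sets C-e and C-f (Re face of C-e; trans from the E enal); the endo mode sets C-a with its H syn to quinolone B, as the closing syn oxypalladation/β-hydride elimination needs; C-c is dictated by the O-B tether.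

Key step: step 9

Remark: O-A is carried as a 2-(trimethylsilyl)ethyl ether and O-B as a benzyl ether. An O-allyl group beside the C3 iodide would cyclise or ionise under zerovalent palladium, and an acetal-type group would not last in the acidic cycloaddition medium. The acetal-bearing alkenylboronate of step 8 and the catalyst salt of step 9 are taken as purchasable.

**Route**

Step 1
Reactants: 1 2,3-dimethoxyaniline
Product: 3 2,3-dimethoxy-N-methylaniline, via N-(methoxymethyl)-2,3-dimethoxyaniline 2 (not isolated)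
Conditions: (CH2O)n, NaOMe, MeOH, reflux; then NaBH4, reflux
Reagents that add atoms: paraformaldehyde (as formaldehyde), C=O
Why: Condensation with formaldehyde in methanolic NaOMe stops at the N-(methoxymethyl)aniline, whose hydride reduction gives only the mono-N-methyl aniline (reductive amination).

Step 2
Reactants: 3 2,3-dimethoxy-N-methylaniline; 4 diethyl malonate
Product: 6 4-hydroxy-7,8-dimethoxy-1-methylquinolin-2(1H)-one, via malonamate ester 5 (not isolated)
Conditions: Ph2O, 250 °C, EtOH distilled off
Reagents that add atoms: none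
Why: Thermal aminolysis of one ester is followed by intramolecular C-acylation (Friedel–Crafts-type, through the acyl ketene) at the only free ortho position, which is para to the 3-methoxy group, so the 4-hydroxy-2-quinolone forms with the 7,8-dimethoxy pattern.

Step 3
Reactants: 6 4-hydroxy-7,8-dimethoxy-1-methylquinolin-2(1H)-one
Product: 7 4-hydroxy-3-iodo-7,8-dimethoxy-1-methylquinolin-2(1H)-one
Conditions: NIS, DMF, 0 °C to rt
Reagents that add atoms: N-iodosuccinimide, O=C1CCC(=O)N1I
Why: C3 is the nucleophilic carbon of an enolised β-dicarbonyl unit and undergoes electrophilic iodination far faster than the benzo ring.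

Step 4
Reactants: 7 4-hydroxy-3-iodo-7,8-dimethoxy-1-methylquinolin-2(1H)-one
Product: 8 3-iodo-7,8-dimethoxy-1-methyl-4-[2-(trimethylsilyl)ethoxy]quinolin-2(1H)-one (quinolone A iodide)
Conditions: Me3SiCH2CH2OH, PPh3, DIAD, THF, 0 °C to rt
Reagents that add atoms: 2-(trimethylsilyl)ethanol, C[Si](C)(C)CCO
Why: Mitsunobu alkylation of the acidic enol by the primary alcohol occurs at O4 and gives a vinylogous ester that withstands base, mild acid and organometallic reagents yet is cleaved by fluoride.

Step 5
Reactants: 7 4-hydroxy-3-iodo-7,8-dimethoxy-1-methylquinolin-2(1H)-one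
Product: 9 4-(benzyloxy)-3-iodo-7,8-dimethoxy-1-methylquinolin-2(1H)-one (quinolone B iodide)
Conditions: BnBr, K2CO3, DMF, rt
Reagents that add atoms: benzyl bromide, BrCc1ccccc1
Why: Williamson alkylation of the quinolonate in a polar aprotic solvent goes to O4 because C3 is blocked by iodine.

Step 6
Reactants: 10 2-methylbut-1-en-3-yne
Product: 11 4,4,5,5-tetramethyl-2-[(1E)-3-methylbuta-1,3-dien-1-yl]-1,3,2-dioxaborolane
Conditions: HBpin, Cp2Zr(H)Cl (5 mol %), Et3N (10 mol %), neat, sealed tube, 40 °C
Reagents that add atoms: pinacolborane, [H]B1OC(C)(C)C(C)(C)O1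
Why: Cp2Zr(H)Cl-catalysed hydroboration adds H and B syn and anti-Markovnikov to the terminal alkyne in preference to the 1,1-disubstituted alkene, which gives the E dienylboronate.

Step 7
Reactants: 8 quinolone A iodide; 11 E dienylboronate
Product: 12 7,8-dimethoxy-1-methyl-3-[(1E)-3-methylbuta-1,3-dien-1-yl]-4-[2-(trimethylsilyl)ethoxy]quinolin-2(1H)-one (diene A)
Conditions: Pd(dppf)Cl2 (5 mol %), K3PO4, dioxane–H2O (5:1), 80 °C
Reagents that add atoms: none
Why: Suzuki–Miyaura coupling (oxidative addition of zerovalent palladium into C3–I, transmetallation of the alkenylboronate, reductive elimination) keeps the E geometry, and the silylethyl ether is inert to aqueous phosphate.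

Step 8
Reactants: 9 quinolone B iodide; 13 2-[(1E)-3,3-diethoxyprop-1-en-1-yl]-4,4,5,5-tetramethyl-1,3,2-dioxaborolane
Product: 15 (2E)-3-[4-(benzyloxy)-7,8-dimethoxy-1-methyl-2-oxo-1,2-dihydroquinolin-3-yl]prop-2-enal (enal B), via diethyl acetal 14 (not isolated)
Conditions: Pd(dppf)Cl2 (5 mol %), K3PO4, dioxane–H2O (5:1), 80 °C; then 1 M HCl, THF, rt
Reagents that add atoms: water, O
Why: Suzuki–Miyaura coupling installs the E three-carbon unit as its acetal, which avoids polymerisable acrolein, and dilute acid then unmasks the conjugated aldehyde without touching the benzyl vinylogous ester.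

Step 9
Reactants: 12 diene A; 15 enal B
Product: 16 (1S,2R,6R)-6-[4-(benzyloxy)-7,8-dimethoxy-1-methyl-2-oxo-1,2-dihydroquinolin-3-yl]-2-{7,8-dimethoxy-1-methyl-2-oxo-4-[2-(trimethylsilyl)ethoxy]-1,2-dihydroquinolin-3-yl}-4-methylcyclohex-3-ene-1-carbaldehyde (C1 = C-f, C2 = C-a, C6 = C-e)
Conditions: (5R)-5-benzyl-2,2,3-trimethylimidazolidin-4-one·HCl (20 mol %), 12 (1.5 equiv), MeNO2–H2O (19:1), 1 M, rt
Reagents that add atoms: none
Why: The catalyst condenses with enal 15 to an E-configured unsaturated iminium ion of lowered LUMO, and diene 12 adds in a concerted but asynchronous (4+2) cycloaddition in which the unhindered CH2 terminus C-d bonds ahead to the β-carbon C-e while C-a bonds to the α-carbon C-f, after which hydrolysis releases aldehyde 16 and the catalyst. The closest known reaction type is the imidazolidinone-salt-catalysed enantioselective Diels–Alder reaction of enals with acyclic dienes. The cyclohexene is the only ring closed, by intermolecular suprafacial (4π+2π) cycloaddition that forms C-d–C-e and C-f–C-a. C-e is controlled by the benzyl group of the (5R) catalyst, which covers the Si face of C-e and leaves the Re face open; C-f is controlled by the E geometry of the enal, carried into the trans relation of quinolone B and the formyl group; C-a is controlled by the endo orientation of the iminium unit, which places quinolone A cis to the formyl group and the C-a hydrogen syn to quinolone B. The step needs ortho/para regioselectivity, which the 1-aryl and 3-methyl groups of the diene both supply by placing the largest HOMO coefficient on C-d, and it needs a sufficiently electrophilic dienophile, which is helped by the two ortho substituents twisting quinolone B out of conjugation so that the 4-benzyloxy group deactivates the iminium ion less; the acid-stable silylethyl ether keeps the diene from cyclising to a chromene in the acidic medium.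

Step 10
Reactants: 16 cyclohexene carbaldehyde
Product: 17 (1S,2R,6R)-cyclohex-3-ene-1-carboxylic acid corresponding to 16 (CO2H on C-f)
Conditions: NaClO2, NaH2PO4, 2-methylbut-2-ene, t-BuOH–H2O, 0 °C to rt
Reagents that add atoms: sodium chlorite, [Na+].[O-]Cl=O
Why: Pinnick oxidation converts the aldehyde into the acid in a buffered medium that does not epimerise C-f, while 2-methylbut-2-ene traps hypochlorous acid before it can attack the ring alkene or the methoxyarenes.

Step 11
Reactants: 17 carboxylic acid
Product: 18 methyl (1S,2R,6R)-cyclohex-3-ene-1-carboxylate corresponding to 17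
Conditions: Me3SiCHN2, PhMe–MeOH (4:1), 0 °C
Reagents that add atoms: trimethylsilyldiazomethane, C[Si](C)(C)C=[N+]=[N-]
Why: O-methylation of the acid by the diazoalkane in methanol is neutral and fast, so the α-stereocentre C-f is not touched.

Step 12
Reactants: 18 methyl ester
Product: 19 2-[(1S,2R,6R)-6-(4-benzyloxy quinolone B)-2-(4-silylethoxy quinolone A)-4-methylcyclohex-3-en-1-yl]propan-2-ol (carbinol on C-f)
Conditions: MeMgBr (6 equiv), CeCl3, THF, −78 to 0 °C
Reagents that add atoms: methylmagnesium bromide, C[Mg]Br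
Why: Double Grignard addition, with CeCl3 to raise nucleophilicity and suppress enolisation of the hindered ester, gives the tertiary carbinol, while the quinolone carbonyls are unreactive vinylogous carbamate groups.

Step 13
Reactants: 19 silylethyl-protected carbinol
Product: 20 2-[(1S,2R,6R)-6-(4-benzyloxy quinolone B)-2-(4-hydroxy quinolone A)-4-methylcyclohex-3-en-1-yl]propan-2-ol
Conditions: Bu4NF, THF, rt; AcOH quench
Reagents that add atoms: none
Why: Fluoride attacks silicon and triggers β-elimination of ethene from the 2-silylethyl ether, which frees only the 4-hydroxyl of quinolone A because the benzyl ether and the carbinol are inert to fluoride.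

Step 14
Reactants: 20 hydroxyquinolone carbinol
Product: 21 cis-fused dimethylpyranoquinolone (O-A joins CMe2 to C4 of quinolone A; C-a R, C-e R, C-f S; C-b=C-c alkene and 4'-O-benzyl retained)
Conditions: ZnBr2, MgSO4, CH2Cl2, rt
Reagents that add atoms: none
Why: The Lewis acid ionises the tertiary carbinol and the neighbouring cis-disposed enol oxygen of quinolone A captures the cation in a six-membered closure (the cyclodehydration used for 2,2-dimethylchromans beside a trisubstituted cyclohexene), under conditions too mild to protonate C-b=C-c and with O-B still benzylated so that it cannot compete.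

Step 15
Reactants: 21 benzyl-protected pyranoquinolone
Product: 22 4'-hydroxy pyranoquinolone (21 without the benzyl group)
Conditions: H2 (1 atm), Pd/C (5 %), EtOAc, rt, short reaction time
Reagents that add atoms: none
Why: Hydrogenolysis of the benzyl vinylogous ester, which is as labile as a benzyl ester, is much faster than hydrogenation of the hindered trisubstituted ring alkene.

Step 16
Reactants: 22 4'-hydroxy pyranoquinolone
Product: 23 CNP0237003.1 (C-a=C-b alkene; C-c S with CH3 and O-B; C-e R; C-f S)
Conditions: Pd(OCOCF3)2 (10 mol %), pyridine (40 mol %), 3 Å MS, O2 (1 atm), PhMe, 80 °C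
Reagents that add atoms: none
Why: In this aerobic Wacker-type oxidative cyclisation, divalent palladium bound to the quinolone B enolate adds with O-B across C-b=C-c on one face (syn oxypalladation, O-B to the tertiary carbon C-c), syn β-hydride elimination of the cis hydrogen on C-a moves the alkene to C-a=C-b, and O2 returns zerovalent palladium to the divalent state; C-c can only form with O-B cis to the C-e–C3' bond because the one-carbon bridge C-d allows no other bicyclo[3.3.1] ring.

**Compound list**

1 | 2,3-dimethoxyaniline | COc1cccc(N)c1OC | starting material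
2 | N-(methoxymethyl)-2,3-dimethoxyaniline | COCNc1cccc(OC)c1OC | intermediate
3 | 2,3-dimethoxy-N-methylaniline | CNc1cccc(OC)c1OC | intermediate
4 | diethyl malonate | CCOC(=O)CC(=O)OCC | starting material
5 | ethyl 3-[(2,3-dimethoxyphenyl)(methyl)amino]-3-oxopropanoate | CCOC(=O)CC(=O)N(C)c1cccc(OC)c1OC | intermediate
6 | 4-hydroxy-7,8-dimethoxy-1-methylquinolin-2(1H)-one | COc1ccc2c(O)cc(=O)n(C)c2c1OC | intermediate
7 | 4-hydroxy-3-iodo-7,8-dimethoxy-1-methylquinolin-2(1H)-one | COc1ccc2c(O)c(I)c(=O)n(C)c2c1OC | intermediate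
8 | 3-iodo-7,8-dimethoxy-1-methyl-4-[2-(trimethylsilyl)ethoxy]quinolin-2(1H)-one | COc1ccc2c(OCC[Si](C)(C)C)c(I)c(=O)n(C)c2c1OC | intermediate
9 | 4-(benzyloxy)-3-iodo-7,8-dimethoxy-1-methylquinolin-2(1H)-one | COc1ccc2c(OCc3ccccc3)c(I)c(=O)n(C)c2c1OC | intermediate
10 | 2-methylbut-1-en-3-yne | C=C(C)C#C | starting material
11 | 4,4,5,5-tetramethyl-2-[(1E)-3-methylbuta-1,3-dien-1-yl]-1,3,2-dioxaborolane | C=C(C)/C=C/B1OC(C)(C)C(C)(C)O1 | intermediate
12 | 7,8-dimethoxy-1-methyl-3-[(1E)-3-methylbuta-1,3-dien-1-yl]-4-[2-(trimethylsilyl)ethoxy]quinolin-2(1H)-one | COc1ccc2c(OCC[Si](C)(C)C)c(/C=C/C(C)=C)c(=O)n(C)c2c1OC | intermediate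
13 | 2-[(1E)-3,3-diethoxyprop-1-en-1-yl]-4,4,5,5-tetramethyl-1,3,2-dioxaborolane | CCOC(OCC)/C=C/B1OC(C)(C)C(C)(C)O1 | starting material
14 | 4-(benzyloxy)-3-[(1E)-3,3-diethoxyprop-1-en-1-yl]-7,8-dimethoxy-1-methylquinolin-2(1H)-one | CCOC(OCC)/C=C/c1c(OCc2ccccc2)c2ccc(OC)c(OC)c2n(C)c1=O | intermediate
15 | (2E)-3-[4-(benzyloxy)-7,8-dimethoxy-1-methyl-2-oxo-1,2-dihydroquinolin-3-yl]prop-2-enal | O=C/C=C/c1c(OCc2ccccc2)c2ccc(OC)c(OC)c2n(C)c1=O | intermediate
16 | (1S,2R,6R)-6-(4-benzyloxy quinolone B)-2-(4-silylethoxy quinolone A)-4-methylcyclohex-3-ene-1-carbaldehyde | COc1ccc2c(OCC[Si](C)(C)C)c(c(=O)n(C)c2c1OC)[C@@H]1C=C(C)C[C@@H](c3c(OCc4ccccc4)c4ccc(OC)c(OC)c4n(C)c3=O)[C@@H]1C=O | intermediate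
17 | (1S,2R,6R)-cyclohex-3-ene-1-carboxylic acid corresponding to 16 | COc1ccc2c(OCC[Si](C)(C)C)c(c(=O)n(C)c2c1OC)[C@@H]1C=C(C)C[C@@H](c3c(OCc4ccccc4)c4ccc(OC)c(OC)c4n(C)c3=O)[C@@H]1C(=O)O | intermediate
18 | methyl ester of 17 | COc1ccc2c(OCC[Si](C)(C)C)c(c(=O)n(C)c2c1OC)[C@@H]1C=C(C)C[C@@H](c3c(OCc4ccccc4)c4ccc(OC)c(OC)c4n(C)c3=O)[C@@H]1C(=O)OC | intermediate
19 | 2-[(1S,2R,6R)-6-(4-benzyloxy quinolone B)-2-(4-silylethoxy quinolone A)-4-methylcyclohex-3-en-1-yl]propan-2-ol | COc1ccc2c(OCC[Si](C)(C)C)c(c(=O)n(C)c2c1OC)[C@@H]1C=C(C)C[C@@H](c3c(OCc4ccccc4)c4ccc(OC)c(OC)c4n(C)c3=O)[C@@H]1C(C)(C)O | intermediate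
20 | 2-[(1S,2R,6R)-6-(4-benzyloxy quinolone B)-2-(4-hydroxy quinolone A)-4-methylcyclohex-3-en-1-yl]propan-2-ol | COc1ccc2c(O)c(c(=O)n(C)c2c1OC)[C@@H]1C=C(C)C[C@@H](c3c(OCc4ccccc4)c4ccc(OC)c(OC)c4n(C)c3=O)[C@@H]1C(C)(C)O | intermediate
21 | cis-fused dimethylpyranoquinolone with 4'-O-benzyl quinolone B on C-e (C-a R, C-e R, C-f S) | COc1ccc2c3c(c(=O)n(C)c2c1OC)[C@@H]1C=C(C)C[C@@H](c4c(OCc5ccccc5)c5ccc(OC)c(OC)c5n(C)c4=O)[C@@H]1C(C)(C)O3 | intermediate
22 | cis-fused dimethylpyranoquinolone with 4'-hydroxy quinolone B on C-e (C-a R, C-e R, C-f S) | COc1ccc2c3c(c(=O)n(C)c2c1OC)[C@@H]1C=C(C)C[C@@H](c4c(O)c5ccc(OC)c(OC)c5n(C)c4=O)[C@@H]1C(C)(C)O3 | intermediate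
23 | CNP0237003.1 (C-c S, C-e R, C-f S) | COc1ccc2c3c(c(=O)n(C)c2c1OC)C1=C[C@]2(C)C[C@@H](c4c(c5ccc(OC)c(OC)c5n(C)c4=O)O2)[C@@H]1C(C)(C)O3 | target

**Step count**

Total steps: 16. Longest linear sequence: 13 steps (steps 1, 2, 3, 4, 7, 9, 10, 11, 12, 13, 14, 15, 16; the branch through steps 5 and 8 is equally long).

**Steps most likely to fail**

Step 9. The iminium ion of a β-aryl enal with two ortho substituents and a donor oxygen may react so slowly that acid-promoted loss of the diene outpaces cycloaddition, and endo selectivity may erode under forcing. The fallback changes the activation to an auxiliary-bound, aluminium-chelated dienophile. Setting out from 15, Pinnick oxidation gives the acrylic acid F1. Pivaloyl chloride and Et3N convert it into the mixed pivalic anhydride F2 (not isolated), and (R)-4-benzyloxazolidin-2-one with LiCl gives the enoyl imide F3. Et2AlCl (1.5 equiv, CH2Cl2, −30 °C) and diene 12 should then give the endo cycloadduct imide F4 through the chelated s-cis imide, the diene adding to the Re face of C-e away from the auxiliary benzyl group. LiOH/H2O2 removes the auxiliary and the route is rejoined at acid 17.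

Step 16. Oxypalladation may proceed anti instead of syn, which leaves no β-hydrogen syn to palladium, or the chelating quinolone may inhibit the catalyst, or allylic oxidation may compete. The fallback replaces the one-step oxidative closure by halocyclisation and elimination. Setting out from 22, I2 and NaHCO3 in MeCN at 0 °C should give the trans-diaxial iodo ether F5 by anti addition (O-B to C-c, iodine to C-b on the opposite face). DBU in PhMe at 80 °C then removes the C-a hydrogen, which is anti-periplanar to the C–I bond, in an E2 elimination that gives 23 directly.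

Step 12. The second addition to the ester on C-f, which lies between two carbons bearing bulky quinolones, may stall, or the ester may enolise and be recovered. The fallback builds the carbinol one methyl at a time through the more electrophilic ketone. Setting out from 16, MeMgBr (THF, −78 °C) gives the secondary alcohol F6 as a mixture of carbinol epimers, Dess–Martin oxidation gives the methyl ketone F7, and MeMgBr with CeCl3 then gives carbinol 19, where the route is rejoined.

**Further compounds**

F1 | step 9 | (2E)-3-[4-(benzyloxy)-7,8-dimethoxy-1-methyl-2-oxo-1,2-dihydroquinolin-3-yl]prop-2-enoic acid | OC(=O)/C=C/c1c(OCc2ccccc2)c2ccc(OC)c(OC)c2n(C)c1=O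
F2 | step 9 | mixed anhydride of F1 with pivalic acid | CC(C)(C)C(=O)OC(=O)/C=C/c1c(OCc2ccccc2)c2ccc(OC)c(OC)c2n(C)c1=O
F3 | step 9 | (4R)-4-benzyl-3-{(2E)-3-[4-(benzyloxy)-7,8-dimethoxy-1-methyl-2-oxo-1,2-dihydroquinolin-3-yl]prop-2-enoyl}oxazolidin-2-one | O=C(/C=C/c1c(OCc2ccccc2)c2ccc(OC)c(OC)c2n(C)c1=O)N1[C@H](Cc2ccccc2)COC1=O
F4 | step 9 | N-acyl oxazolidinone of acid 17 with (4R)-4-benzyloxazolidin-2-one (endo cycloadduct imide) | COc1ccc2c(OCC[Si](C)(C)C)c(c(=O)n(C)c2c1OC)[C@@H]1C=C(C)C[C@@H](c3c(OCc4ccccc4)c4ccc(OC)c(OC)c4n(C)c3=O)[C@@H]1C(=O)N1[C@H](Cc2ccccc2)COC1=O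
F5 | step 16 | iodo ether of 22 (O-B on C-c, iodine on C-b trans to O-B, C-a hydrogen anti to iodine) | COc1ccc2c3c(c(=O)n(C)c2c1OC)[C@@H]1[C@H](I)[C@]2(C)C[C@@H](c4c(c5ccc(OC)c(OC)c5n(C)c4=O)O2)[C@@H]1C(C)(C)O3
F6 | step 12 | 1-[(1S,2R,6R)-6-(4-benzyloxy quinolone B)-2-(4-silylethoxy quinolone A)-4-methylcyclohex-3-en-1-yl]ethanol, mixture of carbinol epimers | COc1ccc2c(OCC[Si](C)(C)C)c(c(=O)n(C)c2c1OC)[C@@H]1C=C(C)C[C@@H](c3c(OCc4ccccc4)c4ccc(OC)c(OC)c4n(C)c3=O)[C@@H]1C(C)O
F7 | step 12 | 1-[(1S,2R,6R)-6-(4-benzyloxy quinolone B)-2-(4-silylethoxy quinolone A)-4-methylcyclohex-3-en-1-yl]ethanone | COc1ccc2c(OCC[Si](C)(C)C)c(c(=O)n(C)c2c1OC)[C@@H]1C=C(C)C[C@@H](c3c(OCc4ccccc4)c4ccc(OC)c(OC)c4n(C)c3=O)[C@@H]1C(C)=O
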